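The route rests on opening ring C (the pyranone) at O1–C2 and C4–C4a. This exposes ring A as a 1,3-C,O-dinucleophile (C4a and O1) and the C2–C3–C4 unit as a 1,3-dielectrophile whose C3 oxygen is held as an epoxide. In one operation the C,O-dilithio species from 2-bromo-5-geranyloxyphenol is C-acylated by an enantiopure (2R,3S)-3-arylglycidic morpholine amide, and the liberated ortho-hydroxyaryl epoxy ketone closes by 6-endo opening at the benzylic carbon. C3 is kept by retention and C2 is set by inversion, giving the 2,3-trans (2R,3R) pair. Only fluoride removal of the catechol silyl ethers follows.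

Key step: step 5

Remark (assumption): in step 4, (S)-BINOL is assumed to deliver the (2R,3S)-epoxy amide; should a test run show the opposite sense, (R)-BINOL is used with no other change.

Step 1
Reactants: 1 4-bromoresorcinol; 2 geranyl bromide
Product: 3 2-bromo-5-{[(2E)-3,7-dimethylocta-2,6-dien-1-yl]oxy}phenol
Conditions: NaH (2.1 equiv), DMF, 0 °C; then 2 (1.0 equiv), 0 °C to rt; cold dilute aq. HCl work-up
Reagents that add atoms: none
Why: Williamson etherification through the resorcinol dianion, in which the more basic and unhindered phenoxide para to bromine, not the less basic bromine-flanked one, should be alkylated by the primary allylic bromide in an SN2 reaction that leaves the E-alkene untouched.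

Step 2
Reactants: 4 caffeic acid
Product: 6 (E)-3-[3,4-bis(tert-butyldimethylsilyloxy)phenyl]prop-2-enoic acid, via tris-silylated caffeate 5 (not isolated)
Conditions: TBSCl (3.3 equiv), imidazole (7 equiv), DMF, rt; then AcOH–THF–H2O (3:1:1), rt
Reagents that add atoms: tert-butyldimethylsilyl chloride (TBSCl), CC(C)(C)[Si](C)(C)Cl
Why: Silylation of both phenols and the acid is followed by selective hydrolysis of the silyl ester, which is far more labile to aqueous acetic acid than the aryl silyl ethers, and the E-alkene is not touched.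

Step 3
Reactants: 6 (E)-3-[3,4-bis(tert-butyldimethylsilyloxy)phenyl]prop-2-enoic acid
Product: 7 (E)-3-[3,4-bis(tert-butyldimethylsilyloxy)phenyl]-1-(morpholin-4-yl)prop-2-en-1-one
Conditions: morpholine (1.2 equiv), DCC (1.1 equiv), HOBt (0.2 equiv), CH2Cl2, 0 °C to rt
Reagents that add atoms: morpholine, C1COCCN1
Why: Carbodiimide-mediated amide coupling through the hydroxybenzotriazole active ester gives the morpholine amide, chosen because it is a suitable substrate for the epoxidation of step 4 and a monoacylating agent for organolithiums in step 5.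

Step 4
Reactants: 7 (E)-3-[3,4-bis(tert-butyldimethylsilyloxy)phenyl]-1-(morpholin-4-yl)prop-2-en-1-one
Product: 8 [(2R,3S)-3-[3,4-bis(tert-butyldimethylsilyloxy)phenyl]oxiran-2-yl](morpholin-4-yl)methanone
Conditions: Sm(O-i-Pr)3 (10 mol%), (S)-BINOL (10 mol%), Ph3As=O (10 mol%), TBHP (1.5 equiv, in decane), MS 4 Å, THF, rt
Reagents that add atoms: tert-butyl hydroperoxide (TBHP), CC(C)(C)OO
Why: Lanthanide–BINOL-catalysed nucleophilic epoxidation of an α,β-unsaturated amide (Weitz–Scheffer-type conjugate addition of a samarium-bound tert-butyl peroxide, then ring closure) should attack one face of the amide bound to the chiral samarium binaphthoxide and carry the E-geometry into the trans-epoxide, so that both stereocentres (2R,3S) are set by the catalyst.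

Step 5
Reactants: 3 2-bromo-5-{[(2E)-3,7-dimethylocta-2,6-dien-1-yl]oxy}phenol; 8 [(2R,3S)-3-[3,4-bis(tert-butyldimethylsilyloxy)phenyl]oxiran-2-yl](morpholin-4-yl)methanone
Product: 12 (2R,3R)-2-[3,4-bis(tert-butyldimethylsilyloxy)phenyl]-7-{[(2E)-3,7-dimethylocta-2,6-dien-1-yl]oxy}-3-hydroxy-2,3-dihydro-4H-chromen-4-one, via dilithio phenoxide 9 (not isolated), via tetrahedral adduct 10 (not isolated), via epoxy ketone 11 (not isolated)
Conditions: 3 (1.3 equiv), t-BuLi (3.9 equiv), THF, −78 °C; then 8 (1.0 equiv), −78 to −40 °C; AcOH (4 equiv), −78 °C to rt, then 40 °C, under Ar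
Reagents that add atoms: none
Why: Bromine–lithium exchange on the lithium phenoxide of 3 gives the C,O-dilithio species 9, whose aryl carbon (future C4a) adds to the amide carbonyl of 8 (future C4) to give the chelated tetrahedral adduct 10, which resists collapse until protonation, so that only single acyl substitution occurs (Weinreb-type ketone synthesis with a morpholine amide). Acetic acid then releases the ortho-hydroxyaryl α,β-epoxy ketone 11 together with morpholinium acetate, and in this buffer the phenol oxygen (future O1) opens the epoxide at its benzylic carbon (future C2), the same ring closure as the epoxide stage of the Algar–Flynn–Oyamada reaction. Ring C is thereby closed in the 6-endo-tet mode, the oxygen attacking anti to the breaking benzylic C–O bond. C3 is the untouched α-carbon of the epoxide and keeps the R configuration set in step 4, while C2 is formed with inversion at the benzylic carbon (S in 8, R in 12), which gives the 2,3-trans diequatorial arrangement that is also the thermodynamically preferred one. The step needs 6-endo attack at the benzylic carbon rather than 5-exo attack at the α-carbon (aurone-type benzofuranone), and addition of the aryllithium to the amide rather than to the epoxide or the silyl ethers; the first is secured by the electron-rich 3,4-bis(silyloxy)phenyl group, which weakens the benzylic C–O bond, and by the unsubstituted ring A position ortho to the ketone, the second by the low temperature and the chelating, electrophilic amide.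

Step 6
Reactants: 12 (2R,3R)-2-[3,4-bis(tert-butyldimethylsilyloxy)phenyl]-7-{[(2E)-3,7-dimethylocta-2,6-dien-1-yl]oxy}-3-hydroxy-2,3-dihydro-4H-chromen-4-one
Product: 13 (2R,3R)-2-(3,4-dihydroxyphenyl)-7-{[(2E)-3,7-dimethylocta-2,6-dien-1-yl]oxy}-3-hydroxy-2,3-dihydro-4H-chromen-4-one (CNP0508026.1)
Conditions: TBAF (2.4 equiv), AcOH (3 equiv), THF, 0 °C, under Ar
Reagents that add atoms: none
Why: Fluoride-mediated cleavage of the two aryl silyl ethers under acetic acid buffering keeps the phenols protonated, so that neither ring opening with epimerisation at C2 nor autoxidation to the flavonol should be triggered, and the geranyl ether and both stereocentres are not affected.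

Compound list
1 | 4-bromoresorcinol (4-bromobenzene-1,3-diol) | Oc1ccc(Br)c(O)c1 | starting material
2 | geranyl bromide ((2E)-1-bromo-3,7-dimethylocta-2,6-diene) | CC(C)=CCC/C(C)=C/CBr | starting material
3 | 2-bromo-5-{[(2E)-3,7-dimethylocta-2,6-dien-1-yl]oxy}phenol | CC(C)=CCC/C(C)=C/COc1ccc(Br)c(O)c1 | intermediate
4 | caffeic acid ((E)-3-(3,4-dihydroxyphenyl)prop-2-enoic acid) | OC(=O)/C=C/c1ccc(O)c(O)c1 | starting material
5 | tert-butyldimethylsilyl (E)-3-[3,4-bis(tert-butyldimethylsilyloxy)phenyl]prop-2-enoate (not isolated) | CC(C)(C)[Si](C)(C)OC(=O)/C=C/c1ccc(O[Si](C)(C)C(C)(C)C)c(O[Si](C)(C)C(C)(C)C)c1 | intermediate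
6 | (E)-3-[3,4-bis(tert-butyldimethylsilyloxy)phenyl]prop-2-enoic acid | OC(=O)/C=C/c1ccc(O[Si](C)(C)C(C)(C)C)c(O[Si](C)(C)C(C)(C)C)c1 | intermediate
7 | (E)-3-[3,4-bis(tert-butyldimethylsilyloxy)phenyl]-1-(morpholin-4-yl)prop-2-en-1-one | O=C(/C=C/c1ccc(O[Si](C)(C)C(C)(C)C)c(O[Si](C)(C)C(C)(C)C)c1)N1CCOCC1 | intermediate
8 | [(2R,3S)-3-[3,4-bis(tert-butyldimethylsilyloxy)phenyl]oxiran-2-yl](morpholin-4-yl)methanone (trans-epoxide) | O=C(N1CCOCC1)[C@@H]1O[C@H]1c1ccc(O[Si](C)(C)C(C)(C)C)c(O[Si](C)(C)C(C)(C)C)c1 | intermediate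
9 | lithium 5-{[(2E)-3,7-dimethylocta-2,6-dien-1-yl]oxy}-2-lithiophenoxide (not isolated) | CC(C)=CCC/C(C)=C/COc1ccc([Li])c(O[Li])c1 | intermediate
10 | dilithium salt of the tetrahedral adduct of 9 at the amide carbonyl of 8, (2R,3S)-epoxide intact, hemiaminal carbon undefined (not isolated) | CC(C)=CCC/C(C)=C/COc1ccc(C(O[Li])(N2CCOCC2)[C@@H]2O[C@H]2c2ccc(O[Si](C)(C)C(C)(C)C)c(O[Si](C)(C)C(C)(C)C)c2)c(O[Li])c1 | intermediate
11 | [(2R,3S)-3-[3,4-bis(tert-butyldimethylsilyloxy)phenyl]oxiran-2-yl](4-{[(2E)-3,7-dimethylocta-2,6-dien-1-yl]oxy}-2-hydroxyphenyl)methanone (not isolated) | CC(C)=CCC/C(C)=C/COc1ccc(C(=O)[C@@H]2O[C@H]2c2ccc(O[Si](C)(C)C(C)(C)C)c(O[Si](C)(C)C(C)(C)C)c2)c(O)c1 | intermediate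
12 | (2R,3R)-2-[3,4-bis(tert-butyldimethylsilyloxy)phenyl]-7-{[(2E)-3,7-dimethylocta-2,6-dien-1-yl]oxy}-3-hydroxy-2,3-dihydro-4H-chromen-4-one (2,3-trans) | CC(C)=CCC/C(C)=C/COc1ccc2c(c1)O[C@H](c1ccc(O[Si](C)(C)C(C)(C)C)c(O[Si](C)(C)C(C)(C)C)c1)[C@@H](O)C2=O | intermediate
13 | (2R,3R)-2-(3,4-dihydroxyphenyl)-7-{[(2E)-3,7-dimethylocta-2,6-dien-1-yl]oxy}-3-hydroxy-2,3-dihydro-4H-chromen-4-one (CNP0508026.1) | CC(C)=CCC/C(C)=C/COc1ccc2c(c1)O[C@H](c1ccc(O)c(O)c1)[C@@H](O)C2=O | target

Total step count: 6
Longest linear sequence: 5 steps (steps 2, 3, 4, 5 and 6, from caffeic acid)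

Steps most likely to fail

1. Step 5. The aggregated dilithio species may transfer to the amide sluggishly or be quenched by proton transfer, and ring closure may be diverted to attack at the α-carbon of the epoxide. The fallback sets out from 3 and 8 and comes back to the route at 13, absorbing step 6. The phenol of 3 is silylated (TIPSCl, imidazole, DMF, rt) to [2-bromo-5-(geranyloxy)phenoxy]triisopropylsilane F1. Bromine–lithium exchange and addition to 8 (t-BuLi, 2 equiv, Et2O–THF, −78 °C, kept cold to suppress silyl migration from oxygen to carbon; then 8; NH4Cl quench) should give the isolable ortho-silyloxyaryl epoxy ketone F2 from a monolithio arene that is more nucleophilic than 9. TBAF/AcOH (THF, 0 °C to rt) then removes all three silyl groups, and the triphenol epoxy ketone F3 so freed (not isolated) is expected to close ring C in the same 6-endo sense, with C3 untouched, to give 13.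

2. Step 4. Conjugate peroxide addition to the electron-rich, deactivated cinnamamide may be slow or poorly face-selective. The fallback sets out from 6 and comes back at 8. Acid 6 is reduced through its mixed anhydride (i-BuOCOCl, N-methylmorpholine, THF, −10 °C; then NaBH4, H2O) to the allylic alcohol F4. Sharpless asymmetric epoxidation (Ti(O-i-Pr)4, L-(+)-diethyl tartrate, TBHP, MS 4 Å, CH2Cl2, −20 °C) should give the (2S,3S)-epoxy alcohol F5, the face following from the established mnemonic for L-tartrate. Oxidation (Dess–Martin periodinane with NaHCO3, then Pinnick oxidation with NaClO2, NaH2PO4 and 2-methyl-2-butene) gives the glycidic acid F6, which is handled as its sodium salt and coupled at once with morpholine (DCC, HOBt, CH2Cl2) to return 8.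

3. Step 1. Site selection between the two phenoxide oxygens may be poor, and over-alkylation may occur. The fallback sets out from 2 and comes back at 3. Commercial 3-hydroxyphenyl benzoate is brominated para to its free hydroxyl group (NBS, MeCN, 0 °C) to 2-bromo-5-hydroxyphenyl benzoate F7, in which the directing hydroxyl fixes the position of bromine. The free phenol is alkylated with 2 (K2CO3, acetone, rt) to the benzoate F8. Methanolysis (K2CO3, MeOH, 0 °C) then frees the phenol ortho to bromine and gives 3.

Further compounds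
F1 | step 5 | [2-bromo-5-{[(2E)-3,7-dimethylocta-2,6-dien-1-yl]oxy}phenoxy]triisopropylsilane | CC(C)=CCC/C(C)=C/COc1ccc(Br)c(O[Si](C(C)C)(C(C)C)C(C)C)c1
F2 | step 5 | [(2R,3S)-3-[3,4-bis(tert-butyldimethylsilyloxy)phenyl]oxiran-2-yl](4-{[(2E)-3,7-dimethylocta-2,6-dien-1-yl]oxy}-2-(triisopropylsilyloxy)phenyl)methanone | CC(C)=CCC/C(C)=C/COc1ccc(C(=O)[C@@H]2O[C@H]2c2ccc(O[Si](C)(C)C(C)(C)C)c(O[Si](C)(C)C(C)(C)C)c2)c(O[Si](C(C)C)(C(C)C)C(C)C)c1
F3 | step 5 | [(2R,3S)-3-(3,4-dihydroxyphenyl)oxiran-2-yl](4-{[(2E)-3,7-dimethylocta-2,6-dien-1-yl]oxy}-2-hydroxyphenyl)methanone (not isolated) | CC(C)=CCC/C(C)=C/COc1ccc(C(=O)[C@@H]2O[C@H]2c2ccc(O)c(O)c2)c(O)c1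
F4 | step 4 | (E)-3-[3,4-bis(tert-butyldimethylsilyloxy)phenyl]prop-2-en-1-ol | OC/C=C/c1ccc(O[Si](C)(C)C(C)(C)C)c(O[Si](C)(C)C(C)(C)C)c1
F5 | step 4 | [(2S,3S)-3-[3,4-bis(tert-butyldimethylsilyloxy)phenyl]oxiran-2-yl]methanol | OC[C@@H]1O[C@H]1c1ccc(O[Si](C)(C)C(C)(C)C)c(O[Si](C)(C)C(C)(C)C)c1
F6 | step 4 | (2R,3S)-3-[3,4-bis(tert-butyldimethylsilyloxy)phenyl]oxirane-2-carboxylic acid | OC(=O)[C@@H]1O[C@H]1c1ccc(O[Si](C)(C)C(C)(C)C)c(O[Si](C)(C)C(C)(C)C)c1
F7 | step 1 | 2-bromo-5-hydroxyphenyl benzoate | Oc1ccc(Br)c(OC(=O)c2ccccc2)c1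
F8 | step 1 | 2-bromo-5-{[(2E)-3,7-dimethylocta-2,6-dien-1-yl]oxy}phenyl benzoate | CC(C)=CCC/C(C)=C/COc1ccc(Br)c(OC(=O)c2ccccc2)c1
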